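Time came first for me, since temperature and added ligand had moved together between the earlier runs, zeta and theta, and two runs could not part them.

| flask | left-handed substrate | right-handed substrate | reagent | free catalyst | added ligand | temperature | remark | time |
|---|---|---|---|---|---|---|---|---|
| zeta | 0.030 M | 0.030 M | 0.036 M (fed, over 80 s) | 0.15 mM | 0.086 mM | 95 °C | run made earlier; the fed solution adds 0.50 times the starting volume |  |
| theta | 0.030 M | 0.030 M | 0.036 M (fed, over 80 s) | 0.15 mM | 0.26 mM | 106 °C | run made earlier; the fed solution adds 0.50 times the starting volume |  |
| oak | 0.030 M | 0.030 M | 0.0360 M | 0.15 mM | 0.060 mM | 100 °C | everything together at the start, the whole solution of reagent included, so that from the start the volume is larger by 0.50 times the starting volume | 4.0 h |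
| larch | 0.030 M | 0.030 M | 0.0360 M (fed, over 80 s) | 0.15 mM | 0.20 mM | 100 °C | the fed solution adds 0.50 times the starting volume | 4.0 h |

| run | time / h | left-handed product / % |
|---|---|---|
| zeta | 0.333 | 14.0 |
| zeta | 0.667 | 22.4 |
| zeta | 1.00 | 25.1 |
| zeta | 2.00 | 28.3 |
| zeta | 4.00 | 26.4 |
| theta | 0.333 | 14.9 |
| theta | 0.667 | 21.1 |
| theta | 1.00 | 23.3 |
| theta | 2.00 | 24.1 |
| theta | 4.00 | 25.7 |

(readings scatter by 0.5 percentage points)

- the winner by amount of left-handed product, in percent of the left-handed substrate and right-handed substrate together charged; "neither" if no more than 2 percentage points parts them (oak / larch / neither)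
- how much left-handed product is there at the end, in percent of the left-handed substrate and right-handed substrate together charged: oak
- how much left-handed product is there at the end, in percent of the left-handed substrate and right-handed substrate together charged: larch

- free catalyst is single-handed; left-handed substrate and right-handed substrate are mirror images of each other, charged as a racemate, each of them at the stated concentration
- charges are per starting volume, the dose included; the dosed solution carries all of it
- the analysis behind the earlier runs scatters by 0.5 percentage points, standard deviation

I took each run's plateau as the mean of its last two readings of left-handed product: 27.4% for zeta and 24.9% for theta. From the first two readings I reckoned how fast the gap to that plateau closed, which gave 0.233 h and 0.239 h. Their mean, 0.236 h, is τ, the half-time of the gap between left-handed product and its plateau.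

I held τ against the run time 4.0 h. Oak and larch each lasted 16.9 half-times by this reading, so I expected both to end on the plateau. The feed of 80 s is shorter than τ, so I dropped it. Oak's ligand, 0.060 mM, lay below the tested range, but 100 °C lay between the run temperatures, so I committed to the mean plateau, 26.1%, for both flasks.

The forecast gave 26.5% for oak, 26% for larch and neither as the winner, holding that “dosing versus all-at-once should hardly matter”.

The flasks gave 25.6% for oak and 25.5% for larch, so the answer to the first question was neither.

    free catalyst + left-handed substrate ⇌ catalyst intermediate A (K = 640 M⁻¹, k = 1550 M⁻¹ min⁻¹, Ea = 64.0 kJ mol⁻¹, ΔH = −46.0 kJ mol⁻¹)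
    free catalyst + right-handed substrate ⇌ catalyst intermediate B (K = 21.0 M⁻¹, k = 22100 M⁻¹ min⁻¹, Ea = 46.0 kJ mol⁻¹, ΔH = −23.0 kJ mol⁻¹)
    reagent + catalyst intermediate A → free catalyst + left-handed product (k = 252 M⁻¹ min⁻¹, Ea = 45.0 kJ mol⁻¹)
    reagent + catalyst intermediate B → free catalyst + right-handed product (k = 11.3 M⁻¹ min⁻¹, Ea = 82.0 kJ mol⁻¹)
    left-handed product ⇌ right-handed product (k = 0.0144 min⁻¹, Ea = 129 kJ mol⁻¹)
    free catalyst + added ligand ⇌ idle complex (K = 6450 M⁻¹, k = 421 M⁻¹ min⁻¹, Ea = 44.0 kJ mol⁻¹, ΔH = 14.0 kJ mol⁻¹)
    reagent → decomposition product (k = 1.82 × 10⁻⁵ min⁻¹, Ea = 124 kJ mol⁻¹)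
    (constants at 100 °C)

The neighbouring flask was oak kept at 75 °C, colder than zeta, the colder of the earlier runs. Taken at face value, τ of 0.236 h allowed it 16.9 half-times, so the reckoning said 26.1%, but it gave 37.3%, with right-handed product at 4.16%.

The numbers in the tables are calculated for substances that don't exist; scatter was added.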